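## Retrosynthetic overview

1. 12 ⇒ 2 × 9 + 5 + 2 CH2O: both CH2 bridges are cut last (formaldehyde / quinone-methide coupling; no ring is formed there).
2. Aromatic ring of 5 ⇒ open-chain tetraketide ester 4 by C6→C1 Claisen closure (the polyketide-synthase mode); 4 is unmasked in the flask from pyrone 3, which comes from triacetic acid lactone 1 + methyl butanoate 2.
3. Dienone ring of 9 ⇒ gem-dimethyl tetraketide ester 8 by the same C6→C1 Claisen closure; 8 comes from the 1,3-dianion of heptane-2,4-dione 6 + dimethyl dimethylmalonate 7 (formal [3+3]).
4. Ring order: the arene of 5 and the dienone ring of 9 are made in two parallel one-pot steps; the three rings are then joined through two CH2 units in the last step.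

Assumption: the target (filixic acid BBB, C36H44O12) has no stereocentre and no stereogenic double bond, so it is achiral and needs no stereocontrol; tautomers are drawn as in the given SMILES.

## Route

Step 1
Reactants: 1 4-hydroxy-6-methyl-2H-pyran-2-one (triacetic acid lactone); 2 methyl butanoate
Product: 5 1-(2,4,6-trihydroxyphenyl)butan-1-one (phlorobutyrophenone), via acylmethyl pyrone 3 (not isolated), via tetraketide ester 4 (not isolated)
Conditions: 1 (2.0 equiv), LDA (4.1 equiv, commercial solution), THF/DMPU, −78 °C; 2 (1.0 equiv), −78 → 0 °C; then Mg(OMe)2 (8 equiv) in MeOH, reflux, 12 h; 2 M HCl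
Reagents that add atoms: none
Why: Proposed new method: a one-pot merger of two known reaction types, namely ester acylation of the 6-methyl carbanion of the pyrone dianion (Hauser–Harris dianion Claisen condensation, giving 3) and the magnesium methoxide-induced pyrone-to-phloroglucinol rearrangement, in which methoxide opens the enol lactone to the Mg-chelated tetraketide ester 4 and the doubly activated C6 then attacks the C1 ester (biomimetic C6→C1 Claisen cyclisation) before irreversible enolisation to the arene, with Mg chelation of the 3,5,7-trioxo array holding the ketones as enolates so that the competing C2→C7 aldol closure is suppressed; no stereocentre is formed.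

Step 2
Reactants: 6 heptane-2,4-dione; 7 dimethyl 2,2-dimethylpropanedioate (dimethyl dimethylmalonate)
Product: 9 2-butanoyl-3,5-dihydroxy-6,6-dimethylcyclohexa-2,4-dien-1-one (butyrylfilicinic acid), via dimethyl tetraketide ester 8 (not isolated)
Conditions: 6 (1.2 equiv), LDA (3.6 equiv, commercial solution), THF, −78 → 0 °C; 7 (1.0 equiv), −78 °C → rt; then Mg(OMe)2 (6 equiv) in MeOH, reflux, 12 h; 2 M HCl; product taken into aq NaHCO3 and re-acidified
Reagents that add atoms: none
Why: Proposed new method: a formal [3+3] Claisen/Claisen annulation whose closest known reaction types are the Hauser–Harris acylation of β-diketone 1,3-dianions by non-enolisable esters and the Dieckmann-type closure onto α,α-dimethyl esters used for syncarpic acid-type cyclic triones, the reasoning being that the terminal carbanion of the dianion of 6 is acylated by one ester of 7 to give 8, whose quaternary C2 cannot enolise (so the C2→C7 aldol mode is impossible, while enolisation of C3/C5 protects against retro-Claisen cleavage), leaving Mg-templated attack of C6 on the remaining ester, assisted by the gem-dimethyl effect and pulled forward by formation of the chelated, strongly acidic acyl-trione anion; no stereocentre is formed.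

Step 3
Reactants: 9 butyrylfilicinic acid (2.2 equiv); 5 phlorobutyrophenone (1.0 equiv)
Product: 12 filixic acid BBB (target), via methylene-trione 10 (not isolated), via mono-bridged dimer 11 (not isolated)
Conditions: 1% aq KOH, N2, 0 °C; 37% aq CH2O (2.1 equiv) added over 30 min; rt, 15 min; 1 M HCl; chromatography / recrystallisation
Reagents that add atoms: formaldehyde, C=O
Why: Base-mediated formaldehyde methylene-bridging of acylphloroglucinols (Knoevenagel condensation followed by Michael/Friedel–Crafts-type C-alkylation): the enolate of 9 condenses with formaldehyde to the methylene-trione 10, a quinone-methide-like acceptor that is captured first by one and then by the other free ring carbon of the phloroglucinolate of 5 (11, then 12), mirroring the presumed biosynthetic bridging; no stereocentre is formed.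

## Compound list

1 | 4-hydroxy-6-methyl-2H-pyran-2-one (triacetic acid lactone) | CC1=CC(O)=CC(=O)O1 | starting material
2 | methyl butanoate | CCCC(=O)OC | starting material
3 | 4-hydroxy-6-(2-oxopentyl)-2H-pyran-2-one (acylmethyl pyrone) | CCCC(=O)CC1=CC(O)=CC(=O)O1 | intermediate
4 | methyl 3,5,7-trioxodecanoate (tetraketide ester) | CCCC(=O)CC(=O)CC(=O)CC(=O)OC | intermediate
5 | 1-(2,4,6-trihydroxyphenyl)butan-1-one (phlorobutyrophenone) | CCCC(=O)c1c(O)cc(O)cc1O | intermediate
6 | heptane-2,4-dione | CCCC(=O)CC(C)=O | starting material
7 | dimethyl 2,2-dimethylpropanedioate (dimethyl dimethylmalonate) | COC(=O)C(C)(C)C(=O)OC | starting material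
8 | methyl 2,2-dimethyl-3,5,7-trioxodecanoate (dimethyl tetraketide ester) | CCCC(=O)CC(=O)CC(=O)C(C)(C)C(=O)OC | intermediate
9 | 2-butanoyl-3,5-dihydroxy-6,6-dimethylcyclohexa-2,4-dien-1-one (butyrylfilicinic acid) | CCCC(=O)C1=C(O)C=C(O)C(C)(C)C1=O | intermediate
10 | 2-butanoyl-3-hydroxy-6,6-dimethyl-4-methylidenecyclohex-2-ene-1,5-dione (methylene-trione) | CCCC(=O)C1=C(O)C(=C)C(=O)C(C)(C)C1=O | intermediate
11 | 2-butanoyl-4-[(3-butanoyl-2,4,6-trihydroxyphenyl)methyl]-3,5-dihydroxy-6,6-dimethylcyclohexa-2,4-dien-1-one (mono-bridged dimer) | CCCC(=O)C1=C(O)C(Cc2c(O)cc(O)c(C(=O)CCC)c2O)=C(O)C(C)(C)C1=O | intermediate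
12 | filixic acid BBB: 1-(2,4,6-trihydroxyphenyl)butan-1-one carrying at C3 and at C5 a CH2 group, each bonded to C4 of a 2-butanoyl-3,5-dihydroxy-6,6-dimethylcyclohexa-2,4-dien-1-one unit; achiral | CCCC(=O)C1=C(O)C(Cc2c(O)c(CC3=C(O)C(C)(C)C(=O)C(C(=O)CCC)=C3O)c(O)c(C(=O)CCC)c2O)=C(O)C(C)(C)C1=O | target

## Step count and risks

Total step count: 3. Longest linear sequence: 2 (step 1 → step 3, or step 2 → step 3).

Steps most likely to fail, most risky first:

Step 2 is the least precedented. The Claisen closure onto the neopentyl-type ester may be slow. Tetraketide 8 may instead close through oxygen to a pyrandione, or through its propyl-side α-carbon onto C3 to a resorcinol, and 7 may be acylated twice. The fallback sets out from 5 and comes back to the route at 9. Compound 5 is C,C-dimethylated with iodomethane (2.2 equiv) and NaOMe in MeOH at 0 °C → rt. This dearomatising gem-dimethylation is the classical route to acylfilicinic acids, and 9 is separated from mono- and trimethylated material by bicarbonate extraction and crystallisation. It needs more of 5 from step 1. New compounds on this path: none F0.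

Step 3 is a three-component coupling with statistical by-products. Acceptor 10 is also captured by 9 itself, giving the symmetrical 9–CH2–9 dimer, and hydroxymethylated 5 can oligomerise. Base-mediated exchange of methylene-bis compounds helps, but the yield is likely modest. The fallback sets out from 9 and comes back to the route at 10. Compound 9 is converted by a Mannich reaction (aqueous dimethylamine, formaldehyde, EtOH, rt) into 2-butanoyl-4-[(dimethylamino)methyl]-3,5-dihydroxy-6,6-dimethylcyclohexa-2,4-dien-1-one F2. Heating F2 (2.2 equiv) with 5 in dioxane at 90 °C expels dimethylamine and regenerates 10 with no free 9 present. Only the two ring carbons of 5 can then add, leading through 11 to 12.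

Step 1 has three weak points. The pyrone dianion may be acylated poorly by an enolisable ester, the pyronate of 3 may resist methanolysis, and 4 may close in the aldol mode to the isomeric resorcylate. The fallback sets out from 1 and comes back to the route at 4. The pyrone is opened first (Mg(OMe)2, MeOH, reflux) to methyl 3,5-dioxohexanoate F1. Its trianion (LDA, THF, 0 °C; F1 in twofold excess) is acylated at C6 by 2 to give 4. Here 4 is isolated (copper chelate or chromatography) and cyclised on its own with Mg(OMe)2 in MeOH to 5.

## Further compounds

F1 | step 1 | methyl 3,5-dioxohexanoate | CC(=O)CC(=O)CC(=O)OC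
F0 | step 2 | none | none
F2 | step 3 | 2-butanoyl-4-[(dimethylamino)methyl]-3,5-dihydroxy-6,6-dimethylcyclohexa-2,4-dien-1-one | CCCC(=O)C1=C(O)C(CN(C)C)=C(O)C(C)(C)C1=O
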